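The cyclohexanone ring of the target (C1 tertiary carbinol bearing CH2OBz, C2 ketone, C3 H2, C4 HOH, C5 HOBz, C6 HOH) contains the aldol retron C2(=O)–C3H2–C4H(OH). Disconnecting C3–C4 and bridging C2 and C4 through oxygen leads back to a 4-C-branched methyl 6-deoxyhex-5-enopyranoside. A Hg(II)-catalysed Ferrier carbocyclisation, placed last, converts this pyranoside into the cyclohexanone, unveils the ketone and sets C4 in one operation, on the unprotected diol dibenzoate. The precursor is built from a glucose-derived 2,3-anhydroalloside. Its oxirane steers a spiro-epoxidation at C-4, and benzoate then opens both epoxides, which installs both esters and the free hydroxyls.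

Key step: step 7

Assumption: compound 1 is bought as a catalogue carbohydrate building block (three classical steps from methyl α-D-glucopyranoside). Sugar locants are used for 1–9, with C-4′ as the branch carbon. The ring locants of the overview are used for 10.

Step 1
Reactants: 1 methyl 2,3-anhydro-4,6-O-[(R)-benzylidene]-α-D-allopyranoside
Product: 2 methyl 2,3-anhydro-4-O-benzoyl-6-bromo-6-deoxy-α-D-allopyranoside
Conditions: NBS, BaCO3, CCl4, reflux
Reagents that add atoms: N-bromosuccinimide, O=C1CCC(=O)N1Br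
Why: Hanessian–Hullar reaction, in which radical bromination of the benzylidene C–H gives a benzoxonium ion that bromide opens at the primary C-6, leaving O-4 as benzoate and the oxirane, the glycoside and all stereocentres untouched.

Step 2
Reactants: 2 methyl 2,3-anhydro-4-O-benzoyl-6-bromo-6-deoxy-α-D-allopyranoside
Product: 3 methyl 2,3-anhydro-6-bromo-6-deoxy-α-D-allopyranoside
Conditions: NaOMe (cat.), MeOH, 0 °C
Reagents that add atoms: none
Why: Zemplén transesterification removes the only ester; the 4-alkoxide is cis to the oxirane oxygen, so no epoxide migration can follow, and cold catalytic base should spare the bromide.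

Step 3
Reactants: 3 methyl 2,3-anhydro-6-bromo-6-deoxy-α-D-allopyranoside
Product: 5 methyl 2,3-anhydro-6-deoxy-α-D-erythro-hex-5-enopyranosid-4-ulose, via bromo-4-ulose 4 (not isolated)
Conditions: Dess–Martin periodinane, CH2Cl2, 0 °C to rt; then Et3N, 0 °C
Reagents that add atoms: none
Why: Dess–Martin oxidation gives a β-bromo ketone whose acidified H-5 is removed by the amine in an E1cB loss of bromide that installs the exocyclic C5=CH2, while H-3 sits on the oxirane and does not enolise, so C-2 and C-3 are safe.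

Step 4
Reactants: 5 methyl 2,3-anhydro-6-deoxy-α-D-erythro-hex-5-enopyranosid-4-ulose
Product: 6 methyl 2,3:4,4′-dianhydro-6-deoxy-4-C-(hydroxymethyl)-α-D-ribo-hex-5-enopyranoside (spiro-oxirane, O-4 on the α-face, CH2 on the β-face)
Conditions: Me3S+ I−, NaH, DMSO–THF, −5 °C
Reagents that add atoms: trimethylsulfonium iodide, C[S+](C)C.[I-]
Why: Corey–Chaykovsky epoxidation, in which the unstabilised sulfonium ylide adds 1,2 to the enone from the open β-face, anti to the adjacent α-oxirane oxygen, so closure of the betaine leaves O-4 on the α-face and the new CH2 on the β-face, which is the configuration of C1 of the target.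

Step 5
Reactants: 6 methyl 2,3:4,4′-dianhydro-6-deoxy-4-C-(hydroxymethyl)-α-D-ribo-hex-5-enopyranoside
Product: 7 methyl 2,3-anhydro-4-C-(benzoyloxymethyl)-6-deoxy-α-D-ribo-hex-5-enopyranoside (4-OH α, CH2OBz β)
Conditions: PhCO2H, PhCO2Cs (cat.), DMF, 60 °C
Reagents that add atoms: benzoic acid, O=C(O)c1ccccc1
Why: Buffered SN2 opening by benzoate at the primary CH2 of the spiro-oxirane should be much faster than attack at the secondary carbons of the 2,3-oxirane, SN2′ attack is disfavoured because C-6 is the electron-rich end of an enol ether, and C-4 is not touched.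

Step 6
Reactants: 7 methyl 2,3-anhydro-4-C-(benzoyloxymethyl)-6-deoxy-α-D-ribo-hex-5-enopyranoside
Product: 8 methyl 2-O-benzoyl-4-C-(benzoyloxymethyl)-6-deoxy-α-D-arabino-hex-5-enopyranoside (2-OBz β, 3-OH α, 4-OH α)
Conditions: PhCO2H, Ti(OiPr)4, CH2Cl2, rt
Reagents that add atoms: benzoic acid, O=C(O)c1ccccc1
Why: Titanium(IV)-mediated opening of a 2,3-epoxy alcohol, in which the tertiary 4-OH, cis to the oxirane, binds titanium and directs benzoate to the distal carbon C-2 (C-3 is also neopentyl, and C-2 attack is the Fürst–Plattner path in the half-chair with axial OMe), giving inversion at C-2 and the α-3-OH.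

Step 7
Reactants: 8 methyl 2-O-benzoyl-4-C-(benzoyloxymethyl)-6-deoxy-α-D-arabino-hex-5-enopyranoside
Product: 10 [(1S,2S,3R,4R)-3-(benzoyloxy)-1,2,4-trihydroxy-6-oxocyclohexyl]methyl benzoate, via open-chain mercurio keto-aldehyde 9 (not isolated)
Conditions: Hg(OCOCF3)2 (10 mol %), acetone–H2O 3:1, rt
Reagents that add atoms: water, O
Why: Hg(II) adds to C-6 of the enol ether and water to C-5, the hemiketal collapses, the ring oxygen leaves with C-1 as a hemiacetal that loses methanol, and the resulting α-mercurio ketone (a regiospecific mercury enolate) adds to the aldehyde before protonolysis returns Hg(II). This is the Ferrier carbocyclisation (Ferrier II reaction) of a hex-5-enopyranoside, which runs in aqueous acetone and is compatible with benzoates. The carbocycle closes by a 6-(enolendo)-exo-trig aldol that forms C3–C4. The only new stereocentre, C4, is set in a chair transition state that keeps CH2OBz, 6-OH and 5-OBz equatorial and the metal-bound aldehyde oxygen axial, which places the new hydroxyl trans to the former sugar 3-OH (C6–OH), the usual sense of this reaction. The step needs one enolate and mild conditions: the second α-carbon (C1) is quaternary, and the near-neutral medium should avoid benzoate migration, E1cB loss of the new β-hydroxyl and epimerisation at C5. The anomeric centre is destroyed on the way, so its configuration does not matter.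

Compound list
1 | methyl 2,3-anhydro-4,6-O-[(R)-benzylidene]-α-D-allopyranoside | CO[C@@H]1[C@@H]2O[C@@H]2[C@@H]3O[C@H](c4ccccc4)OC[C@H]3O1 | starting material
2 | methyl 2,3-anhydro-4-O-benzoyl-6-bromo-6-deoxy-α-D-allopyranoside | CO[C@@H]1[C@@H]2O[C@@H]2[C@H](OC(=O)c3ccccc3)[C@@H](CBr)O1 | intermediate
3 | methyl 2,3-anhydro-6-bromo-6-deoxy-α-D-allopyranoside | CO[C@@H]1[C@@H]2O[C@@H]2[C@H](O)[C@@H](CBr)O1 | intermediate
4 | methyl 2,3-anhydro-6-bromo-6-deoxy-α-D-ribo-hexopyranosid-4-ulose | CO[C@@H]1[C@@H]2O[C@@H]2C(=O)[C@@H](CBr)O1 | intermediate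
5 | methyl 2,3-anhydro-6-deoxy-α-D-erythro-hex-5-enopyranosid-4-ulose | CO[C@@H]1[C@@H]2O[C@@H]2C(=O)C(=C)O1 | intermediate
6 | methyl 2,3:4,4′-dianhydro-6-deoxy-4-C-(hydroxymethyl)-α-D-ribo-hex-5-enopyranoside | CO[C@@H]1[C@@H]2O[C@@H]2[C@@]3(CO3)C(=C)O1 | intermediate
7 | methyl 2,3-anhydro-4-C-(benzoyloxymethyl)-6-deoxy-α-D-ribo-hex-5-enopyranoside | CO[C@@H]1[C@@H]2O[C@@H]2[C@@](O)(COC(=O)c3ccccc3)C(=C)O1 | intermediate
8 | methyl 2-O-benzoyl-4-C-(benzoyloxymethyl)-6-deoxy-α-D-arabino-hex-5-enopyranoside | CO[C@@H]1[C@@H](OC(=O)c2ccccc2)[C@H](O)[C@@](O)(COC(=O)c2ccccc2)C(=C)O1 | intermediate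
9 | 2-O-benzoyl-4-C-(benzoyloxymethyl)-6-deoxy-6-(trifluoroacetoxymercurio)-D-arabino-hexos-5-ulose, open chain | O=C[C@@H](OC(=O)c1ccccc1)[C@H](O)[C@@](O)(COC(=O)c1ccccc1)C(=O)C[Hg]OC(=O)C(F)(F)F | intermediate
10 | [(1S,2S,3R,4R)-3-(benzoyloxy)-1,2,4-trihydroxy-6-oxocyclohexyl]methyl benzoate | O=C(OC[C@@]1(O)C(=O)C[C@@H](O)[C@@H](OC(=O)c2ccccc2)[C@@H]1O)c1ccccc1 | target

Total step count: 7. Longest linear sequence: 7 steps (1 to 10).

Steps most likely to fail

Step 6. Regiocontrol in the oxirane opening may be lost through attack at C-3 or participation of the neighbouring primary benzoate. Titanium may also promote acyl migration between O-2 and O-3, or alcohol may add across the enol ether. The fallback opens the 2,3-oxirane first, while the benzylidene ring still locks the pyranose so that only trans-diaxial attack at C-2 is possible.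
- It sets out from 1. PhCO2H and PhCO2Cs in DMF at 110 °C should give methyl 2-O-benzoyl-4,6-O-benzylidene-α-D-altropyranoside F1.
- TBSOTf and 2,6-lutidine give its 3-O-tert-butyldimethylsilyl ether F2.
- Hydrogenolysis (H2, Pd(OH)2/C, EtOAc) gives the 4,6-diol F3.
- I2, PPh3 and imidazole give the 6-iodide F4.
- Dess–Martin oxidation followed by Et3N leads through the iodo-4-ulose F5 to the enone F6.
- The sulfonium ylide adds anti to the axial 3-silyloxy group to give the spiro-oxirane F7.
- Buffered benzoate opens it to the silylated hydroxy dibenzoate F8.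
- HF·pyridine removes the silyl group, and the route is rejoined at 8.

Step 7. The liberated aldehyde may rest as a furanose lactol on the free tertiary 4-OH. The aldol would then become slow, which leaves time for dehydration of the β-hydroxy ketone or erosion of facial selectivity. The fallback replaces organomercury activation by enamine catalysis. It sets out from 8, where brief treatment with aqueous acetic acid hydrolyses the enol ether and the glycoside to 2-O-benzoyl-4-C-(benzoyloxymethyl)-6-deoxy-D-arabino-hexos-5-ulose F11. This compound is a set of hemiacetals in equilibrium with the open keto-aldehyde. The matched enantiomer of proline in DMSO at rt closes it in a 6-enolendo aldol, and the route is rejoined at 10.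

Step 4. Conjugate addition, attack on the 2,3-oxirane or base-induced oligomerisation of the labile α-alkoxy enone may compete with 1,2-addition of the ylide. The fallback uses nucleophilic hydroxymethylation with a weakly basic Grignard reagent.
- It sets out from 5. (iPrO)Me2SiCH2MgCl in THF at −78 °C adds 1,2 from the β-face to give the 4-C-[(isopropoxydimethylsilyl)methyl] carbinol F9.
- Tamao–Fleming oxidation (KF, KHCO3, H2O2) gives the 4-C-(hydroxymethyl) diol F10.
- BzCl and 2,4,6-collidine at −40 °C acylate only the primary hydroxyl, and the route is rejoined at 7.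

Further compounds
F1 | step 6 | methyl 2-O-benzoyl-4,6-O-[(R)-benzylidene]-α-D-altropyranoside | CO[C@@H]1[C@@H](OC(=O)c2ccccc2)[C@H](O)[C@@H]3O[C@H](c4ccccc4)OC[C@H]3O1
F2 | step 6 | methyl 2-O-benzoyl-4,6-O-[(R)-benzylidene]-3-O-(tert-butyldimethylsilyl)-α-D-altropyranoside | CO[C@@H]1[C@@H](OC(=O)c2ccccc2)[C@H](O[Si](C)(C)C(C)(C)C)[C@@H]3O[C@H](c4ccccc4)OC[C@H]3O1
F3 | step 6 | methyl 2-O-benzoyl-3-O-(tert-butyldimethylsilyl)-α-D-altropyranoside | CO[C@@H]1[C@@H](OC(=O)c2ccccc2)[C@H](O[Si](C)(C)C(C)(C)C)[C@H](O)[C@@H](CO)O1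
F4 | step 6 | methyl 2-O-benzoyl-3-O-(tert-butyldimethylsilyl)-6-deoxy-6-iodo-α-D-altropyranoside | CO[C@@H]1[C@@H](OC(=O)c2ccccc2)[C@H](O[Si](C)(C)C(C)(C)C)[C@H](O)[C@@H](CI)O1
F5 | step 6 | methyl 2-O-benzoyl-3-O-(tert-butyldimethylsilyl)-6-deoxy-6-iodo-α-D-arabino-hexopyranosid-4-ulose | CO[C@@H]1[C@@H](OC(=O)c2ccccc2)[C@H](O[Si](C)(C)C(C)(C)C)C(=O)[C@@H](CI)O1
F6 | step 6 | methyl 2-O-benzoyl-3-O-(tert-butyldimethylsilyl)-6-deoxy-α-D-threo-hex-5-enopyranosid-4-ulose | CO[C@@H]1[C@@H](OC(=O)c2ccccc2)[C@H](O[Si](C)(C)C(C)(C)C)C(=O)C(=C)O1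
F7 | step 6 | methyl 4,4′-anhydro-2-O-benzoyl-3-O-(tert-butyldimethylsilyl)-6-deoxy-4-C-(hydroxymethyl)-α-D-arabino-hex-5-enopyranoside | CO[C@@H]1[C@@H](OC(=O)c2ccccc2)[C@H](O[Si](C)(C)C(C)(C)C)[C@@]3(CO3)C(=C)O1
F8 | step 6 | methyl 2-O-benzoyl-4-C-(benzoyloxymethyl)-3-O-(tert-butyldimethylsilyl)-6-deoxy-α-D-arabino-hex-5-enopyranoside | CO[C@@H]1[C@@H](OC(=O)c2ccccc2)[C@H](O[Si](C)(C)C(C)(C)C)[C@@](O)(COC(=O)c2ccccc2)C(=C)O1
F9 | step 4 | methyl 2,3-anhydro-6-deoxy-4-C-[(isopropoxydimethylsilyl)methyl]-α-D-ribo-hex-5-enopyranoside | CO[C@@H]1[C@@H]2O[C@@H]2[C@@](O)(C[Si](C)(C)OC(C)C)C(=C)O1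
F10 | step 4 | methyl 2,3-anhydro-6-deoxy-4-C-(hydroxymethyl)-α-D-ribo-hex-5-enopyranoside | CO[C@@H]1[C@@H]2O[C@@H]2[C@@](O)(CO)C(=C)O1
F11 | step 7 | 2-O-benzoyl-4-C-(benzoyloxymethyl)-6-deoxy-D-arabino-hexos-5-ulose, open-chain form | O=C[C@@H](OC(=O)c1ccccc1)[C@H](O)[C@@](O)(COC(=O)c1ccccc1)C(C)=O
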